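## Analysis of the target

The target is a germacranolide of the melampolide type. In germacrane numbering the ten-membered ring C1–C10 carries a Z trisubstituted alkene C1=C10 (methyl C14 on C10), an E trisubstituted alkene C4=C5 (methyl C15 on C4) and a free allylic hydroxyl on C2. An α-methylene-γ-butyrolactone is fused trans across C6–C7 (O6–C12(=O)–C11(=C13H2)–C7), and O8 bears the ester of (2R,3R)-2-(hydroxymethyl)-3-methyloxirane-2-carboxylic acid, the epoxide of a Z-configured 2-(hydroxymethyl)but-2-enoic acid. The ring stereocentres are 2R, 6R, 7R and 8R: H6 and H7 are anti on the lactone, O8 is anti to the C7–C11 bond and 1,3-anti to O6, and C2 is separated from this triad by the C4=C5 alkene. Sensitive groups are the methylene lactone (a Michael acceptor), the glycidic ester next to a primary alcohol, two allylic C–O bonds and a 1,5-diene in a medium ring that is open to acid-induced transannular cyclisation. The hard part is the ten-membered ring: an end-to-end closure pays entropy and transannular strain, and the two trisubstituted alkenes must come out with opposite, defined geometry. The strategy rests on one feature: the oxygenated C8 faces C4 of the E alkene across the ring. A C4–C8 bond turns the ring into a bicyclo[5.3.0]decene (five-membered ring C4–C5–C6–C7–C8, seven-membered ring C8–C9–C10=C1–C2–C3–C4) in which the Z alkene is enforced by ring size, and heterolysis of that bond with a leaving group on C5 returns C8=O and the C4=C5 alkene.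

## Retrosynthetic reasoning

The two TBS ethers of 41 are removed last to give 42. The allylic C2 hydroxyl and the side-chain hydroxyl would otherwise interfere with the oxidation and the acylation that precede.

The O6–C12 acyl bond of lactone 41 is cut to the 1,4-diol 38. The methylene lactone is the most electrophilic group and is therefore made as late as possible, by oxidation of the primary allylic C12 alcohol in the presence of the secondary C6 alcohol, which then closes the ring. Diol 38 comes from 36 by unmasking C12 (37) and then C6.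

The ester bond at O8 of 36 is cut to alcohol 24 and acid 34. This keeps the route convergent and lets the two epoxide stereocentres be set on a four-carbon fragment.

Alcohol 24 is traced to ketone 23 (C8–H bond). The ketone is the direct product of the ring-forming step, and reduction removes its acidity at C7 at once.

In 23 the C8 carbonyl and the E C4=C5 alkene are joined again by a C4–C8 bond, with a sulfonate placed on C5. This gives the cis-fused hydroazulene 21. The cut is made here because the forward reaction, a fragmentation, forms no bond across a medium ring and translates the cis relation of the C4 methyl and the C5 sulfonate into the E alkene. In 21 the angular methyl, the 3a-hydroxyl, the C5 mesylate, the C7 propenyl group and the C2 silyloxy group lie on one face, and the C6 silyloxy group on the other.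

Mesylate 21 comes from alcohol 20, and 20 from ketone 19 (C5–H bond). The reduction has to place the C5 oxygen cis to the angular methyl.

The C1=C10 alkene of 19 is opened to the vinyl and 2-methylallyl groups of 18. Ring-closing metathesis forms the seven-membered ring, which can only hold the Z alkene.

In 18 the C6–O bond is removed (Rubottom oxidation of enol ether 16), and in 16 the C8–C9 bond (1,2-addition to ketone 15). The order matters: C5 stays masked as its enol ether while C8 is attacked, and the tertiary alkoxide never meets a C5 ketone under basic conditions, so a retro-aldol opening is avoided.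

The C7–C11 bond of 15 is cut to enedione 8 and the alkenyl unit of 11, which is made from 9 and 10. Apart from the remote C2 centre, 8 has a mirror plane, so one catalytic conjugate addition sets C4 and C7 together and leaves the enolate that becomes 15.

Enedione 8 goes back through 7, 6 and 5 to the allylated dione 3, and to 1 and 2. C2 is set by a reagent-controlled vinylation of aldehyde 5.

Acid 34 comes from epoxy alcohol 32 by oxidation, and 32 from allylic alcohol 31 by Sharpless epoxidation. 31 is reached from 25 through 27, 28 and 29; the bromine of 27 marks the position cis to the methyl group, which ends as the carboxyl carbon.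

## Alternatives that were turned down

Alternative 1: The lactone is cut at O6–C12 and C11–C12, so that the carbonyl carbon comes from carbon monoxide. In the forward step the trans 6-hydroxy-7-ethynyl cyclodecadiene A1 would be cyclocarbonylated with a palladium chloride/tin chloride/phosphine catalyst to the protected germacranolide A2. In its favour, the most fragile group is made in one step from a robust terminal alkyne, and no C12 oxygen has to be carried. Against it, A1 already contains the ten-membered ring and both trisubstituted alkenes, so the real problem is left to another, unnamed ring-forming step. The acidic hydridopalladium medium also endangers a 1,5-diene with an allylic silyl ether, and the C8 ester would be put on after the lactone, with a PMB removal and a hindered acylation next to the Michael acceptor. For the lactone alone this route is shorter than the chosen end-game (one step against three). The chosen strategy offers a solution for the ring and the alkene geometry instead, and forms the lactone after the ester by a mild oxidation.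

Alternative 2: The carbocycle is cut at C7–C8. In the forward step the aldehyde A3, which carries a 3-(tributylstannylmethyl)butenolide, would be closed by a boron trifluoride-promoted SE2' allylation to the 8-hydroxy germacranolide A4. In its favour, one event forms the ring, the C7–C8 bond, both new stereocentres and the exocyclic methylene, and the C8 hydroxyl is freed for acylation, so it needs fewer steps after ring closure than the chosen route. Against it, a ten-membered ring is closed end to end under high dilution, and the configuration at C7 and C8 is decided in a strained transition state without a reliable model. The Z and the E alkene must each be built separately in the chain, the β,γ-unsaturated aldehyde can slip into conjugation, and the Lewis acid threatens the allylic stannane and the allylic silyl ether. The chosen fragmentation is unimolecular within a bicycle, needs no dilution and derives the alkene geometry from sp3 centres. Its price is a longer sequence.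

Alternative 3: The ring is cut at C5–C6 together with the C4–methyl bond. In the forward step the ynal A5 would undergo a nickel-catalysed alkylative cyclisation with dimethylzinc to the cyclodecadienol A6. In its favour, syn addition across the alkyne gives the E alkene with its methyl group, the ring and the C6 carbinol at once, and the two chain ends are easy to make. On the alkene it is as direct as the fragmentation and more convergent. Against it, the oxanickelacycle must close a ten-membered ring around an endocyclic E alkene, so direct methyl transfer to the aldehyde and oligomerisation compete, and the C6 configuration relative to C7 is uncertain. The lactone carbons are also carried as an acetonide-protected 1,3-diol that needs several further steps (differentiation, oxidation, dehydration) on the sensitive ring. The chosen route offers stereospecificity, and C6 and C7 are fixed on a five-membered ring before the large ring exists.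

Key step: step 13

Remark: germacrane numbering (C1–C15) is used for positions in the Why lines; the chiral ligands of steps 3 and 7 are assumed to be used as the antipode that gives the configuration drawn, to be assigned in a test reaction.
Remark: metal alkoxides that are only protonated on work-up are not numbered, with the exception of alkoxide 22.

## Steps

Step 1
Reactants: 1 2-methylcyclopentane-1,3-dione; 2 allyl bromide
Product: 3 2-methyl-2-(prop-2-en-1-yl)cyclopentane-1,3-dione
Conditions: NaOH, H2O, rt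
Reagents that add atoms: none
Why: C-allylation (SN2) of the stabilised dione enolate in water, where hydrogen bonding suppresses O-alkylation, should give the 2,2-disubstituted dione; no stereocentre arises because the product keeps a mirror plane.

Step 2
Reactants: 3 2-methyl-2-(prop-2-en-1-yl)cyclopentane-1,3-dione
Product: 5 (1-methyl-2,5-dioxocyclopentyl)acetaldehyde, via secondary ozonide 4 (not isolated)
Conditions: O3, CH2Cl2, −78 °C; then Me2S, −78 °C → rt
Reagents that add atoms: ozone O=[O+][O-]
Why: Ozonolysis of the only alkene (cycloaddition, cycloreversion, recombination to the ozonide) followed by reductive cleavage with the sulfide should give the aldehyde; the ketones are inert.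

Step 3
Reactants: 5 (1-methyl-2,5-dioxocyclopentyl)acetaldehyde
Product: 6 2-[(2R)-2-hydroxybut-3-en-1-yl]-2-methylcyclopentane-1,3-dione
Conditions: vinyl iodide, CrCl2, NiCl2 (cat.), chiral oxazoline–sulfonamide ligand, THF, rt
Reagents that add atoms: vinyl iodide C=CI
Why: Asymmetric Nozaki–Hiyama–Kishi vinylation: the vinylchromium reagent adds to the aldehyde and leaves the ketones alone, and the chiral ligand on chromium sets C2 (R). The carbinol may rest as a hemiketal with a ring ketone, which is opened again on silylation.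

Step 4
Reactants: 6 2-[(2R)-2-hydroxybut-3-en-1-yl]-2-methylcyclopentane-1,3-dione
Product: 7 2-[(2R)-2-{[tert-butyl(dimethyl)silyl]oxy}but-3-en-1-yl]-2-methylcyclopentane-1,3-dione
Conditions: TBSCl, imidazole, DMF, rt
Reagents that add atoms: tert-butyldimethylsilyl chloride CC(C)(C)[Si](C)(C)Cl
Why: Silylation of the secondary carbinol traps the open-chain form and protects O2 to the end of the route.

Step 5
Reactants: 7 2-[(2R)-2-{[tert-butyl(dimethyl)silyl]oxy}but-3-en-1-yl]-2-methylcyclopentane-1,3-dione
Product: 8 2-[(2R)-2-{[tert-butyl(dimethyl)silyl]oxy}but-3-en-1-yl]-2-methylcyclopent-4-ene-1,3-dione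
Conditions: 2-iodoxybenzoic acid (IBX), DMSO/fluorobenzene, 70 °C
Reagents that add atoms: none
Why: IBX dehydrogenation of a ketone through its enol; only C6 and C7 carry α-hydrogens, so a single enedione should form, and the isolated alkene and silyl ether are tolerated.

Step 6
Reactants: 9 2,3-dibromoprop-1-ene; 10 (4-methoxyphenyl)methanol
Product: 11 1-{[(2-bromoprop-2-en-1-yl)oxy]methyl}-4-methoxybenzene
Conditions: NaH, THF, 0 °C → rt
Reagents that add atoms: none
Why: Williamson ether synthesis: the alkoxide displaces the allylic bromide (SN2) while the vinylic bromide is inert.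

Step 7
Reactants: 8 2-[(2R)-2-{[tert-butyl(dimethyl)silyl]oxy}but-3-en-1-yl]-2-methylcyclopent-4-ene-1,3-dione; 11 1-{[(2-bromoprop-2-en-1-yl)oxy]methyl}-4-methoxybenzene
Product: 15 (2S,5R)-2-[(2R)-2-{[tert-butyl(dimethyl)silyl]oxy}but-3-en-1-yl]-5-{3-[(4-methoxyphenyl)methoxy]prop-1-en-2-yl}-2-methyl-3-[(triethylsilyl)oxy]cyclopent-3-en-1-one, via alkenyllithium 12 (not isolated), via alkenylalane 13 (not isolated), via aluminium enolate 14 (not isolated)
Conditions: 11, t-BuLi, Et2O, −78 °C; Me2AlCl; then 8, Cu(OTf)2 (5 mol %), BINOL bis(1-phenylethyl)amine phosphoramidite (10 mol %), −30 °C; then TESOTf, −30 → 0 °C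
Reagents that add atoms: triethylsilyl trifluoromethanesulfonate CC[Si](CC)(CC)OS(=O)(=O)C(F)(F)F
Why: Bromine–lithium exchange and transmetalation give the alkenylalane, which undergoes copper-catalysed asymmetric conjugate addition to the enedione. The alkenyl group enters anti to the larger C4 side chain (cis to the methyl), and the chiral copper complex selects one of the two enone carbons, so C4 and C7 are set together. O-Silylation of the aluminium enolate keeps C5 masked while C8 stays a ketone.

Step 8
Reactants: 15 (2S,5R)-TES enol ether ketone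
Product: 16 (1S,2R,5R)-2-[(2R)-2-{[tert-butyl(dimethyl)silyl]oxy}but-3-en-1-yl]-5-{3-[(4-methoxyphenyl)methoxy]prop-1-en-2-yl}-2-methyl-1-(2-methylprop-2-en-1-yl)-3-[(triethylsilyl)oxy]cyclopent-3-en-1-ol
Conditions: 2-methylallylmagnesium chloride, THF, −78 °C
Reagents that add atoms: 2-methylallylmagnesium chloride CC(=C)C[Mg]Cl
Why: An allyl-type Grignard reagent adds through a six-membered transition state to the only free ketone faster than it enolises it. Attack anti to the C7 alkenyl group and the C4 methyl places C9 cis to the C3 chain, as the later ring closure requires, and the enol ether is untouched.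

Step 9
Reactants: 16 (1S,2R,5R)-cyclopentenol
Product: 18 (2R,3S,4S,5S)-2-[(2R)-2-{[tert-butyl(dimethyl)silyl]oxy}but-3-en-1-yl]-3-hydroxy-4-{3-[(4-methoxyphenyl)methoxy]prop-1-en-2-yl}-2-methyl-3-(2-methylprop-2-en-1-yl)-5-[(triethylsilyl)oxy]cyclopentan-1-one, via silyloxy epoxide 17 (not isolated)
Conditions: dimethyldioxirane, acetone/CH2Cl2, −78 → 0 °C; then rt
Reagents that add atoms: dimethyldioxirane CC1(C)OO1
Why: Rubottom oxidation: the dioxirane epoxidises the electron-rich silyl enol ether in preference to the other alkenes, from the face opposite the adjacent C7 substituent and the C4 methyl. The 2-silyloxy epoxide then collapses with a 1,4-silyl shift to the α-silyloxy ketone, which sets C6.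

Step 10
Reactants: 18 (2R,3S,4S,5S)-cyclopentanone
Product: 19 (2S,3S,3aS,7R,8aR)-7-{[tert-butyl(dimethyl)silyl]oxy}-3a-hydroxy-3-{3-[(4-methoxyphenyl)methoxy]prop-1-en-2-yl}-5,8a-dimethyl-2-[(triethylsilyl)oxy]-3,3a,4,7,8,8a-hexahydroazulen-1(2H)-one
Conditions: second-generation Grubbs catalyst [(H2IMes)(PCy3)Cl2Ru=CHPh] (5 mol %), CH2Cl2, 40 °C
Reagents that add atoms: none
Why: Ring-closing metathesis between the vinyl group (initiation site) and the 2-methylallyl group, both on the same ring face, closes the cis-fused seven-membered ring, whose size forces the trisubstituted C1=C10 alkene to be Z. The C11 methylene lies on the other face and cannot close a ring.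

Step 11
Reactants: 19 (2S,3S,3aS,7R,8aR)-hexahydroazulenone
Product: 20 (1S,2S,3S,3aS,7R,8aS)-7-{[tert-butyl(dimethyl)silyl]oxy}-3-{3-[(4-methoxyphenyl)methoxy]prop-1-en-2-yl}-5,8a-dimethyl-2-[(triethylsilyl)oxy]-1,2,3,3a,4,7,8,8a-octahydroazulene-1,3a-diol
Conditions: (S)-2-methyl-CBS-oxazaborolidine [(3aS)-1-methyl-3,3-diphenyltetrahydro-1H,3H-pyrrolo[1,2-c][1,3,2]oxazaborole], catecholborane, toluene, −78 → −40 °C; then MeOH, aq NaHCO3
Reagents that add atoms: none
Why: Corey–Bakshi–Shibata reduction with catecholborane, which spares the alkenes. The catalyst binds the ketone anti to the quaternary C4 flank and delivers hydride to the face opposite the angular methyl, the face that the methyl and the borylated 3a-oxygen also leave open, so the C5 carbinol should form cis to the methyl. The 3a-hydroxyl is capped as a catechol borate without a B–H bond and cannot deliver hydride to the wrong face.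

Step 12
Reactants: 20 (1S,2S,3S,3aS,7R,8aS)-octahydroazulene-1,3a-diol
Product: 21 (1S,2S,3S,3aS,7R,8aS)-7-{[tert-butyl(dimethyl)silyl]oxy}-3a-hydroxy-3-{3-[(4-methoxyphenyl)methoxy]prop-1-en-2-yl}-5,8a-dimethyl-2-[(triethylsilyl)oxy]-1,2,3,3a,4,7,8,8a-octahydroazulen-1-yl methanesulfonate
Conditions: MsCl, Et3N, CH2Cl2, −20 → 0 °C
Reagents that add atoms: methanesulfonyl chloride CS(=O)(=O)Cl
Why: Sulfonylation through sulfene, which is small enough for the neopentyl-type secondary alcohol; the tertiary ring-fusion alcohol is too hindered, and triethylamine is too weak a base to start the fragmentation.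

Step 13
Reactants: 21 (1S,2S,3S,3aS,7R,8aS)-hydroxy mesylate
Product: 23 (3Z,5R,7E,9R,10S)-5-{[tert-butyl(dimethyl)silyl]oxy}-10-{3-[(4-methoxyphenyl)methoxy]prop-1-en-2-yl}-3,7-dimethyl-9-[(triethylsilyl)oxy]cyclodeca-3,7-dien-1-one, via potassium alkoxide 22 (not isolated)
Conditions: KOtBu (1.05 equiv), THF, −78 → −20 °C; then pH 7 buffer, −78 °C
Reagents that add atoms: none
Why: Grob (Wharton-type) fragmentation of a cyclic 1,3-diol monosulfonate. The base forms the tertiary C8 alkoxide 22, whose lone pair pushes into the C4–C8 σ bond; this bond is antiperiplanar to the pseudo-equatorial C5–OMs bond, so C8=O and C4=C5 form as the mesylate leaves in one concerted step. No ring is closed end to end: the ten-membered ring appears when the bond shared by the five- and seven-membered rings is cut, which avoids the entropic and transannular cost of a medium-ring cyclisation. No stereocentre is created; C4, C5 and C8 are erased, and C2, C6 and C7 are untouched. The alkene geometry is stereospecific: the C4 substituent cis to the mesylate (the methyl) ends cis to C6, which is the E alkene, and the Z C1=C10 alkene is carried over from the seven-membered ring. The substrate blocks the competing paths: oxetane formation needs a back-side attack that the cis 1,3-relation of O8 and the mesylate forbids, anti E2 is impossible because H6 is cis to the mesylate and C4 has no hydrogen, and a retro-aldol is excluded because C5 is no longer a carbonyl. One equivalent of base at low temperature leaves no free base to epimerise C7 or to expel the C6 silyloxy group from the β,γ-unsaturated ketone, which is reduced directly.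

Step 14
Reactants: 23 (3Z,5R,7E,9R,10S)-cyclodecadienone
Product: 24 (1R,3Z,5R,7E,9R,10R)-5-{[tert-butyl(dimethyl)silyl]oxy}-10-{3-[(4-methoxyphenyl)methoxy]prop-1-en-2-yl}-3,7-dimethyl-9-[(triethylsilyl)oxy]cyclodeca-3,7-dien-1-ol
Conditions: crude 23, NaBH4, CeCl3·7H2O, MeOH/THF, −78 °C
Reagents that add atoms: none
Why: Luche reduction under non-basic conditions, run at once so that the C6 silyloxy group is not lost by β-elimination. Felkin–Anh addition with the oxygenated C6 as the perpendicular group places O8 anti to the C7–C11 bond and 1,3-anti to O6, which is the 8R carbinol.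

Step 15
Reactants: 25 (2E)-but-2-enal
Product: 27 (2Z)-2-bromobut-2-enal, via 2,3-dibromobutanal 26 (not isolated)
Conditions: Br2, CH2Cl2, −20 °C; then Et3N, 0 °C → rt
Reagents that add atoms: bromine BrBr
Why: Bromine addition followed by E2 loss of HBr (the acidic α-hydrogen and the β-bromide) gives the α-bromo enal; the Z isomer, with bromine cis to the methyl group, is the stable one.

Step 16
Reactants: 27 (2Z)-2-bromobut-2-enal
Product: 28 (2Z)-2-bromobut-2-en-1-ol
Conditions: NaBH4, CeCl3·7H2O, MeOH, 0 °C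
Reagents that add atoms: none
Why: Luche 1,2-reduction of the enal; the vinylic bromide and the alkene geometry are unaffected.

Step 17
Reactants: 28 (2Z)-2-bromobut-2-en-1-ol
Product: 29 {[(2Z)-2-bromobut-2-en-1-yl]oxy}(tert-butyl)dimethylsilane
Conditions: TBSCl, imidazole, CH2Cl2, rt
Reagents that add atoms: tert-butyldimethylsilyl chloride CC(C)(C)[Si](C)(C)Cl
Why: Silylation of the primary alcohol, which becomes the protected hydroxymethyl arm trans to the methyl group.

Step 18
Reactants: 29 {[(2Z)-2-bromobut-2-en-1-yl]oxy}(tert-butyl)dimethylsilane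
Product: 31 (2E)-2-({[tert-butyl(dimethyl)silyl]oxy}methyl)but-2-en-1-ol, via alkenyllithium 30 (not isolated)
Conditions: t-BuLi (2.1 equiv), Et2O, −78 °C; then CH2O (gas, from paraformaldehyde), −78 → 0 °C
Reagents that add atoms: formaldehyde C=O
Why: Bromine–lithium exchange with retention of alkene geometry and hydroxymethylation put the new CH2OH cis to the methyl group; at −78 °C silyl migration to carbon is slow.

Step 19
Reactants: 31 (2E)-2-({[tert-butyl(dimethyl)silyl]oxy}methyl)but-2-en-1-ol
Product: 32 [(2R,3R)-2-({[tert-butyl(dimethyl)silyl]oxy}methyl)-3-methyloxiran-2-yl]methanol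
Conditions: Ti(OiPr)4, L-(+)-diethyl tartrate, t-BuOOH, 4 Å MS, CH2Cl2, −20 °C
Reagents that add atoms: tert-butyl hydroperoxide CC(C)(C)OO
Why: Sharpless asymmetric epoxidation directed by the free allylic hydroxyl. L-(+)-Tartrate delivers oxygen to the same alkene face as in the (2S,3S) series of simple allylic alcohols, which here carries the descriptors 2R,3R; the small cis methyl group is tolerated.

Step 20
Reactants: 32 [(2R,3R)-2-({[tert-butyl(dimethyl)silyl]oxy}methyl)-3-methyloxiran-2-yl]methanol
Product: 34 (2R,3R)-2-({[tert-butyl(dimethyl)silyl]oxy}methyl)-3-methyloxirane-2-carboxylic acid, via epoxy aldehyde 33 (not isolated)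
Conditions: 2,2,6,6-tetramethylpiperidin-1-oxyl (TEMPO, cat.), PhI(OAc)2, MeCN/H2O, rt
Reagents that add atoms: water O
Why: Oxoammonium oxidation to the aldehyde, whose hydrate is oxidised on to the acid; the conditions are close to neutral, so the epoxide and the silyl ether should survive.

Step 21
Reactants: 24 (1R,3Z,5R,7E,9R,10R)-cyclodecadienol; 34 (2R,3R)-epoxy acid
Product: 36 (1R,3Z,5R,7E,9R,10R)-5-{[tert-butyl(dimethyl)silyl]oxy}-10-{3-[(4-methoxyphenyl)methoxy]prop-1-en-2-yl}-3,7-dimethyl-9-[(triethylsilyl)oxy]cyclodeca-3,7-dien-1-yl (2R,3R)-2-({[tert-butyl(dimethyl)silyl]oxy}methyl)-3-methyloxirane-2-carboxylate, via mixed anhydride 35 (not isolated)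
Conditions: 2-methyl-6-nitrobenzoic anhydride, Et3N, 4-(dimethylamino)pyridine (DMAP), CH2Cl2, rt
Reagents that add atoms: none
Why: Shiina esterification: the mixed anhydride transfers the hindered glycidic acyl group through the acylpyridinium ion to the only free hydroxyl; no stereocentre is touched.

Step 22
Reactants: 36 PMB ether ester
Product: 37 (1R,3Z,5R,7E,9R,10R)-5-{[tert-butyl(dimethyl)silyl]oxy}-10-(3-hydroxyprop-1-en-2-yl)-3,7-dimethyl-9-[(triethylsilyl)oxy]cyclodeca-3,7-dien-1-yl (2R,3R)-2-({[tert-butyl(dimethyl)silyl]oxy}methyl)-3-methyloxirane-2-carboxylate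
Conditions: DDQ, CH2Cl2/pH 7 buffer, 0 °C
Reagents that add atoms: none
Why: Oxidative cleavage of the 4-methoxybenzyl ether by hydride abstraction and hydrolysis; the buffer protects the silyl ethers and the epoxide.

Step 23
Reactants: 37 C12 alcohol
Product: 38 (1R,3Z,5R,7E,9R,10S)-5-{[tert-butyl(dimethyl)silyl]oxy}-9-hydroxy-10-(3-hydroxyprop-1-en-2-yl)-3,7-dimethylcyclodeca-3,7-dien-1-yl (2R,3R)-2-({[tert-butyl(dimethyl)silyl]oxy}methyl)-3-methyloxirane-2-carboxylate
Conditions: pyridinium p-toluenesulfonate (cat.), MeOH/CH2Cl2, 0 °C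
Reagents that add atoms: none
Why: Acid-catalysed methanolysis removes the triethylsilyl ether much faster than the two TBS ethers, one secondary and one on a neopentyl-type primary carbon.

Step 24
Reactants: 38 1,4-diol
Product: 41 (3aR,4R,6Z,8R,10E,11aR)-8-{[tert-butyl(dimethyl)silyl]oxy}-6,10-dimethyl-3-methylidene-2-oxo-2,3,3a,4,5,8,9,11a-octahydrocyclodeca[b]furan-4-yl (2R,3R)-2-({[tert-butyl(dimethyl)silyl]oxy}methyl)-3-methyloxirane-2-carboxylate, via hydroxy enal 39 (not isolated), via lactol 40 (not isolated)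
Conditions: TEMPO (cat.), PhI(OAc)2, CH2Cl2, rt
Reagents that add atoms: none
Why: Oxidative lactonisation: the oxoammonium salt oxidises the primary allylic alcohol in preference to the secondary one, O6 closes the enal to the lactol, and this is oxidised on to the lactone. The trans ring fusion follows from the fixed C6 and C7 centres.

Step 25
Reactants: 41 bis-silyl lactone
Product: 42 (3aR,4R,6Z,8R,10E,11aR)-8-hydroxy-6,10-dimethyl-3-methylidene-2-oxo-2,3,3a,4,5,8,9,11a-octahydrocyclodeca[b]furan-4-yl (2R,3R)-2-(hydroxymethyl)-3-methyloxirane-2-carboxylate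
Conditions: HF·pyridine, pyridine/THF, 0 °C → rt
Reagents that add atoms: none
Why: Buffered fluoride cleaves both TBS ethers; the electron-poor glycidic epoxide, the ester and the methylene lactone should tolerate these mildly acidic, non-nucleophilic conditions.

## Compound list

1 | 2-methylcyclopentane-1,3-dione | CC1C(=O)CCC1=O | starting material
2 | allyl bromide (3-bromoprop-1-ene) | C=CCBr | starting material
3 | 2-methyl-2-(prop-2-en-1-yl)cyclopentane-1,3-dione | C=CCC1(C)C(=O)CCC1=O | intermediate
4 | 2-methyl-2-[(1,2,4-trioxolan-3-yl)methyl]cyclopentane-1,3-dione (secondary ozonide, not isolated) | CC1(CC2OCOO2)C(=O)CCC1=O | intermediate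
5 | (1-methyl-2,5-dioxocyclopentyl)acetaldehyde | CC1(CC=O)C(=O)CCC1=O | intermediate
6 | 2-[(2R)-2-hydroxybut-3-en-1-yl]-2-methylcyclopentane-1,3-dione | C=C[C@H](O)CC1(C)C(=O)CCC1=O | intermediate
7 | 2-[(2R)-2-{[tert-butyl(dimethyl)silyl]oxy}but-3-en-1-yl]-2-methylcyclopentane-1,3-dione | C=C[C@H](O[Si](C)(C)C(C)(C)C)CC1(C)C(=O)CCC1=O | intermediate
8 | 2-[(2R)-2-{[tert-butyl(dimethyl)silyl]oxy}but-3-en-1-yl]-2-methylcyclopent-4-ene-1,3-dione | C=C[C@H](O[Si](C)(C)C(C)(C)C)CC1(C)C(=O)C=CC1=O | intermediate
9 | 2,3-dibromoprop-1-ene | C=C(Br)CBr | starting material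
10 | (4-methoxyphenyl)methanol | COc1ccc(CO)cc1 | starting material
11 | 1-{[(2-bromoprop-2-en-1-yl)oxy]methyl}-4-methoxybenzene | C=C(Br)COCc1ccc(OC)cc1 | intermediate
12 | {3-[(4-methoxyphenyl)methoxy]prop-1-en-2-yl}lithium (not isolated) | [Li]C(=C)COCc1ccc(OC)cc1 | intermediate
13 | {3-[(4-methoxyphenyl)methoxy]prop-1-en-2-yl}dimethylaluminium (not isolated) | C[Al](C)C(=C)COCc1ccc(OC)cc1 | intermediate
14 | dimethylaluminium enolate of the conjugate adduct, O–Al on the former C5 carbonyl, ring centres as in 15 (not isolated) | C=C[C@H](O[Si](C)(C)C(C)(C)C)C[C@@]1(C)C(O[Al](C)C)=C[C@H](C(=C)COCc2ccc(OC)cc2)C1=O | intermediate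
15 | (2S,5R)-2-[(2R)-2-{[tert-butyl(dimethyl)silyl]oxy}but-3-en-1-yl]-5-{3-[(4-methoxyphenyl)methoxy]prop-1-en-2-yl}-2-methyl-3-[(triethylsilyl)oxy]cyclopent-3-en-1-one | C=C[C@H](O[Si](C)(C)C(C)(C)C)C[C@@]1(C)C(O[Si](CC)(CC)CC)=C[C@H](C(=C)COCc2ccc(OC)cc2)C1=O | intermediate
16 | (1S,2R,5R)-2-[(2R)-2-{[tert-butyl(dimethyl)silyl]oxy}but-3-en-1-yl]-5-{3-[(4-methoxyphenyl)methoxy]prop-1-en-2-yl}-2-methyl-1-(2-methylprop-2-en-1-yl)-3-[(triethylsilyl)oxy]cyclopent-3-en-1-ol | C=C[C@H](O[Si](C)(C)C(C)(C)C)C[C@@]1(C)C(O[Si](CC)(CC)CC)=C[C@H](C(=C)COCc2ccc(OC)cc2)[C@@]1(O)CC(C)=C | intermediate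
17 | 2-silyloxy epoxide of 16: oxirane across the former enol ether carbons, oxygen on the face opposite the neighbouring propenyl group (not isolated) | C=C[C@H](O[Si](C)(C)C(C)(C)C)C[C@@]1(C)[C@@]2(O[Si](CC)(CC)CC)O[C@H]2[C@H](C(=C)COCc3ccc(OC)cc3)[C@@]1(O)CC(C)=C | intermediate
18 | (2R,3S,4S,5S)-2-[(2R)-2-{[tert-butyl(dimethyl)silyl]oxy}but-3-en-1-yl]-3-hydroxy-4-{3-[(4-methoxyphenyl)methoxy]prop-1-en-2-yl}-2-methyl-3-(2-methylprop-2-en-1-yl)-5-[(triethylsilyl)oxy]cyclopentan-1-one | C=C[C@H](O[Si](C)(C)C(C)(C)C)C[C@@]1(C)C(=O)[C@@H](O[Si](CC)(CC)CC)[C@H](C(=C)COCc2ccc(OC)cc2)[C@@]1(O)CC(C)=C | intermediate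
19 | (2S,3S,3aS,7R,8aR)-7-{[tert-butyl(dimethyl)silyl]oxy}-3a-hydroxy-3-{3-[(4-methoxyphenyl)methoxy]prop-1-en-2-yl}-5,8a-dimethyl-2-[(triethylsilyl)oxy]-3,3a,4,7,8,8a-hexahydroazulen-1(2H)-one | C[C@@]12C[C@@H](O[Si](C)(C)C(C)(C)C)C=C(C)C[C@]1(O)[C@@H](C(=C)COCc3ccc(OC)cc3)[C@H](O[Si](CC)(CC)CC)C2=O | intermediate
20 | (1S,2S,3S,3aS,7R,8aS)-7-{[tert-butyl(dimethyl)silyl]oxy}-3-{3-[(4-methoxyphenyl)methoxy]prop-1-en-2-yl}-5,8a-dimethyl-2-[(triethylsilyl)oxy]-1,2,3,3a,4,7,8,8a-octahydroazulene-1,3a-diol | C[C@@]12C[C@@H](O[Si](C)(C)C(C)(C)C)C=C(C)C[C@]1(O)[C@@H](C(=C)COCc3ccc(OC)cc3)[C@H](O[Si](CC)(CC)CC)[C@H]2O | intermediate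
21 | (1S,2S,3S,3aS,7R,8aS)-7-{[tert-butyl(dimethyl)silyl]oxy}-3a-hydroxy-3-{3-[(4-methoxyphenyl)methoxy]prop-1-en-2-yl}-5,8a-dimethyl-2-[(triethylsilyl)oxy]-1,2,3,3a,4,7,8,8a-octahydroazulen-1-yl methanesulfonate | C[C@@]12C[C@@H](O[Si](C)(C)C(C)(C)C)C=C(C)C[C@]1(O)[C@@H](C(=C)COCc3ccc(OC)cc3)[C@H](O[Si](CC)(CC)CC)[C@H]2OS(C)(=O)=O | intermediate
22 | potassium alkoxide of 21, deprotonated at the 3a-hydroxyl (not isolated) | C[C@@]12C[C@@H](O[Si](C)(C)C(C)(C)C)C=C(C)C[C@]1([O-])[C@@H](C(=C)COCc3ccc(OC)cc3)[C@H](O[Si](CC)(CC)CC)[C@H]2OS(C)(=O)=O.[K+] | intermediate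
23 | (3Z,5R,7E,9R,10S)-5-{[tert-butyl(dimethyl)silyl]oxy}-10-{3-[(4-methoxyphenyl)methoxy]prop-1-en-2-yl}-3,7-dimethyl-9-[(triethylsilyl)oxy]cyclodeca-3,7-dien-1-one | C=C(COCc2ccc(OC)cc2)[C@@H]1C(=O)C/C(C)=C\[C@H](O[Si](C)(C)C(C)(C)C)C/C(C)=C/[C@H]1O[Si](CC)(CC)CC | intermediate
24 | (1R,3Z,5R,7E,9R,10R)-5-{[tert-butyl(dimethyl)silyl]oxy}-10-{3-[(4-methoxyphenyl)methoxy]prop-1-en-2-yl}-3,7-dimethyl-9-[(triethylsilyl)oxy]cyclodeca-3,7-dien-1-ol | C=C(COCc2ccc(OC)cc2)[C@@H]1[C@H](O)C/C(C)=C\[C@H](O[Si](C)(C)C(C)(C)C)C/C(C)=C/[C@H]1O[Si](CC)(CC)CC | intermediate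
25 | (2E)-but-2-enal (crotonaldehyde) | C/C=C/C=O | starting material
26 | 2,3-dibromobutanal (not isolated) | CC(Br)C(Br)C=O | intermediate
27 | (2Z)-2-bromobut-2-enal | C/C=C(\Br)C=O | intermediate
28 | (2Z)-2-bromobut-2-en-1-ol | C/C=C(\Br)CO | intermediate
29 | {[(2Z)-2-bromobut-2-en-1-yl]oxy}(tert-butyl)dimethylsilane | C/C=C(\Br)CO[Si](C)(C)C(C)(C)C | intermediate
30 | [(2E)-1-{[tert-butyl(dimethyl)silyl]oxy}but-2-en-2-yl]lithium (not isolated) | C/C=C(\[Li])CO[Si](C)(C)C(C)(C)C | intermediate
31 | (2E)-2-({[tert-butyl(dimethyl)silyl]oxy}methyl)but-2-en-1-ol | C/C=C(\CO)CO[Si](C)(C)C(C)(C)C | intermediate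
32 | [(2R,3R)-2-({[tert-butyl(dimethyl)silyl]oxy}methyl)-3-methyloxiran-2-yl]methanol | OC[C@]1(CO[Si](C)(C)C(C)(C)C)O[C@@H]1C | intermediate
33 | (2R,3R)-2-({[tert-butyl(dimethyl)silyl]oxy}methyl)-3-methyloxirane-2-carbaldehyde (not isolated) | O=C[C@]1(CO[Si](C)(C)C(C)(C)C)O[C@@H]1C | intermediate
34 | (2R,3R)-2-({[tert-butyl(dimethyl)silyl]oxy}methyl)-3-methyloxirane-2-carboxylic acid | OC(=O)[C@]1(CO[Si](C)(C)C(C)(C)C)O[C@@H]1C | intermediate
35 | mixed anhydride of 34 and 2-methyl-6-nitrobenzoic acid (not isolated) | Cc1cccc([N+](=O)[O-])c1C(=O)OC(=O)[C@]1(CO[Si](C)(C)C(C)(C)C)O[C@@H]1C | intermediate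
36 | (1R,3Z,5R,7E,9R,10R)-5-{[tert-butyl(dimethyl)silyl]oxy}-10-{3-[(4-methoxyphenyl)methoxy]prop-1-en-2-yl}-3,7-dimethyl-9-[(triethylsilyl)oxy]cyclodeca-3,7-dien-1-yl (2R,3R)-2-({[tert-butyl(dimethyl)silyl]oxy}methyl)-3-methyloxirane-2-carboxylate | C=C(COCc2ccc(OC)cc2)[C@@H]1[C@H](OC(=O)[C@]3(CO[Si](C)(C)C(C)(C)C)O[C@@H]3C)C/C(C)=C\[C@H](O[Si](C)(C)C(C)(C)C)C/C(C)=C/[C@H]1O[Si](CC)(CC)CC | intermediate
37 | (1R,3Z,5R,7E,9R,10R)-5-{[tert-butyl(dimethyl)silyl]oxy}-10-(3-hydroxyprop-1-en-2-yl)-3,7-dimethyl-9-[(triethylsilyl)oxy]cyclodeca-3,7-dien-1-yl (2R,3R)-2-({[tert-butyl(dimethyl)silyl]oxy}methyl)-3-methyloxirane-2-carboxylate | C=C(CO)[C@@H]1[C@H](OC(=O)[C@]3(CO[Si](C)(C)C(C)(C)C)O[C@@H]3C)C/C(C)=C\[C@H](O[Si](C)(C)C(C)(C)C)C/C(C)=C/[C@H]1O[Si](CC)(CC)CC | intermediate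
38 | (1R,3Z,5R,7E,9R,10S)-5-{[tert-butyl(dimethyl)silyl]oxy}-9-hydroxy-10-(3-hydroxyprop-1-en-2-yl)-3,7-dimethylcyclodeca-3,7-dien-1-yl (2R,3R)-2-({[tert-butyl(dimethyl)silyl]oxy}methyl)-3-methyloxirane-2-carboxylate | C=C(CO)[C@@H]1[C@H](OC(=O)[C@]3(CO[Si](C)(C)C(C)(C)C)O[C@@H]3C)C/C(C)=C\[C@H](O[Si](C)(C)C(C)(C)C)C/C(C)=C/[C@H]1O | intermediate
39 | (1R,3Z,5R,7E,9R,10S)-5-{[tert-butyl(dimethyl)silyl]oxy}-9-hydroxy-3,7-dimethyl-10-(3-oxoprop-1-en-2-yl)cyclodeca-3,7-dien-1-yl (2R,3R)-2-({[tert-butyl(dimethyl)silyl]oxy}methyl)-3-methyloxirane-2-carboxylate (not isolated) | C=C(C=O)[C@@H]1[C@H](OC(=O)[C@]3(CO[Si](C)(C)C(C)(C)C)O[C@@H]3C)C/C(C)=C\[C@H](O[Si](C)(C)C(C)(C)C)C/C(C)=C/[C@H]1O | intermediate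
40 | (3aR,4R,6Z,8R,10E,11aR)-8-{[tert-butyl(dimethyl)silyl]oxy}-2-hydroxy-6,10-dimethyl-3-methylidene-2,3,3a,4,5,8,9,11a-octahydrocyclodeca[b]furan-4-yl (2R,3R)-2-({[tert-butyl(dimethyl)silyl]oxy}methyl)-3-methyloxirane-2-carboxylate (lactol, either C2 epimer, not isolated) | C=C1C(O)O[C@@H]2/C=C(\C)C[C@@H](O[Si](C)(C)C(C)(C)C)/C=C(/C)C[C@@H](OC(=O)[C@]3(CO[Si](C)(C)C(C)(C)C)O[C@@H]3C)[C@@H]12 | intermediate
41 | (3aR,4R,6Z,8R,10E,11aR)-8-{[tert-butyl(dimethyl)silyl]oxy}-6,10-dimethyl-3-methylidene-2-oxo-2,3,3a,4,5,8,9,11a-octahydrocyclodeca[b]furan-4-yl (2R,3R)-2-({[tert-butyl(dimethyl)silyl]oxy}methyl)-3-methyloxirane-2-carboxylate | C=C1C(=O)O[C@@H]2/C=C(\C)C[C@@H](O[Si](C)(C)C(C)(C)C)/C=C(/C)C[C@@H](OC(=O)[C@]3(CO[Si](C)(C)C(C)(C)C)O[C@@H]3C)[C@@H]12 | intermediate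
42 | (3aR,4R,6Z,8R,10E,11aR)-8-hydroxy-6,10-dimethyl-3-methylidene-2-oxo-2,3,3a,4,5,8,9,11a-octahydrocyclodeca[b]furan-4-yl (2R,3R)-2-(hydroxymethyl)-3-methyloxirane-2-carboxylate | C=C1C(=O)O[C@@H]2/C=C(\C)C[C@@H](O)/C=C(/C)C[C@@H](OC(=O)[C@]3(CO)O[C@@H]3C)[C@@H]12 | target

## Step count and least certain steps

Total step count: 25. Longest linear sequence: 18 steps (from 1 through steps 1–5, 7–14 and 21–25); step 6 and steps 15–20 are side branches.

Step 13 (key step). The most likely failure is enolisation of the new β,γ-unsaturated ketone by residual alkoxide, so that the C6 silyloxy group is lost by β-elimination or C7 epimerises. The second is a slow fragmentation, if the five-membered ring cannot bring the C5–O bond close enough to antiperiplanar with C4–C8. Fallback, from 21: silylation of the tertiary hydroxyl (TMSOTf, 2,6-lutidine) gives the 3a-O-trimethylsilyl ether of 21 F1. Anhydrous fluoride (tris(dimethylamino)sulfonium difluorotrimethylsilicate, THF, −78 °C) then releases the alkoxide without any Brønsted base or alcohol present, so that it fragments as it forms. The route is rejoined at 23.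

Step 7. Likely failures are loss of the allylic ether from the alkenyl metal (allene formation) before transfer, weak discrimination between the two enone carbons, and incomplete O-silylation of the aluminium enolate. Fallback, from 11 and 8: palladium-catalysed borylation of 11 (bis(pinacolato)diboron, PdCl2(dppf), KOAc) gives 2-{3-[(4-methoxyphenyl)methoxy]prop-1-en-2-yl}-4,4,5,5-tetramethyl-1,3,2-dioxaborolane F2. Rhodium-catalysed asymmetric 1,4-addition of F2 to 8 (Rh(acac)(C2H4)2, BINAP, aqueous dioxane) gives (2S,4R)-2-[(2R)-2-{[tert-butyl(dimethyl)silyl]oxy}but-3-en-1-yl]-4-{3-[(4-methoxyphenyl)methoxy]prop-1-en-2-yl}-2-methylcyclopentane-1,3-dione F3. Kinetic deprotonation of the unhindered C6 methylene with LDA in the presence of TESCl at −78 °C returns to 15.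

Step 11. The risk is hydride delivery to the wrong face of the crowded C5 ketone, or no reduction at all at a ketone flanked by a quaternary and an oxygenated carbon. The C5 epimer would fragment to the Z alkene. Fallback, from 19: removal of the triethylsilyl group (pyridinium p-toluenesulfonate, MeOH) gives (2S,3S,3aS,7R,8aR)-7-{[tert-butyl(dimethyl)silyl]oxy}-2,3a-dihydroxy-3-{3-[(4-methoxyphenyl)methoxy]prop-1-en-2-yl}-5,8a-dimethyl-3,3a,4,7,8,8a-hexahydroazulen-1(2H)-one F4. Hydroxyl-directed reduction with Me4NBH(OAc)3 in AcOH/MeCN delivers hydride from the C6 hydroxyl on the lower face and gives the trans-diol (1S,2S,3S,3aS,7R,8aS)-7-{[tert-butyl(dimethyl)silyl]oxy}-3-{3-[(4-methoxyphenyl)methoxy]prop-1-en-2-yl}-5,8a-dimethyl-1,2,3,3a,4,7,8,8a-octahydroazulene-1,2,3a-triol F5. Selective silylation of the less hindered C6 hydroxyl (TESCl, imidazole, −20 °C) returns to 20. In this fallback the 3a-hydroxyl could compete as a directing group, and that has to be tested.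

Step 14. The risk is poor facial selectivity in the flexible ten-membered ring, leading to the 8S alcohol. Fallback, from 23: the epimeric alcohol (1S,3Z,5R,7E,9R,10R)-5-{[tert-butyl(dimethyl)silyl]oxy}-10-{3-[(4-methoxyphenyl)methoxy]prop-1-en-2-yl}-3,7-dimethyl-9-[(triethylsilyl)oxy]cyclodeca-3,7-dien-1-ol F6 is esterified with acid 34 under Mitsunobu conditions (PPh3, diisopropyl azodicarboxylate). This inverts C8 and arrives directly at 36.

Step 3. The risk is modest enantioselectivity in the chromium-mediated vinylation of an aldehyde flanked by two ketones. Fallback, from 1: zerovalent-palladium-catalysed alkylation (Pd(PPh3)4, THF) with 2-vinyloxirane gives 2-[(2E)-4-hydroxybut-2-en-1-yl]-2-methylcyclopentane-1,3-dione F7. Sharpless epoxidation with D-(−)-diethyl tartrate gives 2-{[(2R,3R)-3-(hydroxymethyl)oxiran-2-yl]methyl}-2-methylcyclopentane-1,3-dione F8. Iodination (I2, PPh3, imidazole) gives 2-{[(2R,3S)-3-(iodomethyl)oxiran-2-yl]methyl}-2-methylcyclopentane-1,3-dione F9. Reductive opening with zinc in ethanol keeps the C–O bond of the future carbinol and returns to 6.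

## Further compounds

F1 | step 13 | (1S,2S,3S,3aS,7R,8aS)-7-{[tert-butyl(dimethyl)silyl]oxy}-3-{3-[(4-methoxyphenyl)methoxy]prop-1-en-2-yl}-5,8a-dimethyl-2-[(triethylsilyl)oxy]-3a-[(trimethylsilyl)oxy]-1,2,3,3a,4,7,8,8a-octahydroazulen-1-yl methanesulfonate | C[C@@]12C[C@@H](O[Si](C)(C)C(C)(C)C)C=C(C)C[C@]1(O[Si](C)(C)C)[C@@H](C(=C)COCc3ccc(OC)cc3)[C@H](O[Si](CC)(CC)CC)[C@H]2OS(C)(=O)=O
F2 | step 7 | 2-{3-[(4-methoxyphenyl)methoxy]prop-1-en-2-yl}-4,4,5,5-tetramethyl-1,3,2-dioxaborolane | C=C(COCc1ccc(OC)cc1)B1OC(C)(C)C(C)(C)O1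
F3 | step 7 | (2S,4R)-2-[(2R)-2-{[tert-butyl(dimethyl)silyl]oxy}but-3-en-1-yl]-4-{3-[(4-methoxyphenyl)methoxy]prop-1-en-2-yl}-2-methylcyclopentane-1,3-dione | C=C[C@H](O[Si](C)(C)C(C)(C)C)C[C@@]1(C)C(=O)C[C@H](C(=C)COCc2ccc(OC)cc2)C1=O
F4 | step 11 | (2S,3S,3aS,7R,8aR)-7-{[tert-butyl(dimethyl)silyl]oxy}-2,3a-dihydroxy-3-{3-[(4-methoxyphenyl)methoxy]prop-1-en-2-yl}-5,8a-dimethyl-3,3a,4,7,8,8a-hexahydroazulen-1(2H)-one | C[C@@]12C[C@@H](O[Si](C)(C)C(C)(C)C)C=C(C)C[C@]1(O)[C@@H](C(=C)COCc3ccc(OC)cc3)[C@H](O)C2=O
F5 | step 11 | (1S,2S,3S,3aS,7R,8aS)-7-{[tert-butyl(dimethyl)silyl]oxy}-3-{3-[(4-methoxyphenyl)methoxy]prop-1-en-2-yl}-5,8a-dimethyl-1,2,3,3a,4,7,8,8a-octahydroazulene-1,2,3a-triol | C[C@@]12C[C@@H](O[Si](C)(C)C(C)(C)C)C=C(C)C[C@]1(O)[C@@H](C(=C)COCc3ccc(OC)cc3)[C@H](O)[C@H]2O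
F6 | step 14 | (1S,3Z,5R,7E,9R,10R)-5-{[tert-butyl(dimethyl)silyl]oxy}-10-{3-[(4-methoxyphenyl)methoxy]prop-1-en-2-yl}-3,7-dimethyl-9-[(triethylsilyl)oxy]cyclodeca-3,7-dien-1-ol | C=C(COCc2ccc(OC)cc2)[C@@H]1[C@@H](O)C/C(C)=C\[C@H](O[Si](C)(C)C(C)(C)C)C/C(C)=C/[C@H]1O[Si](CC)(CC)CC
F7 | step 3 | 2-[(2E)-4-hydroxybut-2-en-1-yl]-2-methylcyclopentane-1,3-dione | OC/C=C/CC1(C)C(=O)CCC1=O
F8 | step 3 | 2-{[(2R,3R)-3-(hydroxymethyl)oxiran-2-yl]methyl}-2-methylcyclopentane-1,3-dione | O=C1CCC(=O)C1(C)C[C@H]2O[C@@H]2CO
F9 | step 3 | 2-{[(2R,3S)-3-(iodomethyl)oxiran-2-yl]methyl}-2-methylcyclopentane-1,3-dione | O=C1CCC(=O)C1(C)C[C@H]2O[C@@H]2CI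
A1 | alternative 1 | trans 6-hydroxy-7-ethynyl germacra-1(10)Z,4E-diene with O2 triisopropylsilyl and O8 4-methoxybenzyl ethers (cyclocarbonylation substrate) | C#C[C@@H]1[C@H](OCc2ccc(OC)cc2)C/C(C)=C\[C@H](O[Si](C(C)C)(C(C)C)C(C)C)C/C(C)=C/[C@H]1O
A2 | alternative 1 | germacranolide core with O2 triisopropylsilyl and O8 4-methoxybenzyl ethers | C=C1C(=O)O[C@@H]2/C=C(\C)C[C@@H](O[Si](C(C)C)(C(C)C)C(C)C)/C=C(/C)C[C@@H](OCc3ccc(OC)cc3)[C@@H]12
A3 | alternative 2 | open-chain C8 aldehyde bearing the 5-substituted 3-[(tributylstannyl)methyl]furan-2(5H)-one (allylation substrate) | O=CC/C(C)=C\[C@H](O[Si](C(C)C)(C(C)C)C(C)C)C/C(C)=C/[C@H]1OC(=O)C(C[Sn](CCCC)(CCCC)CCCC)=C1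
A4 | alternative 2 | germacranolide core with free C8 hydroxyl and O2 triisopropylsilyl ether | C=C1C(=O)O[C@@H]2/C=C(\C)C[C@@H](O[Si](C(C)C)(C(C)C)C(C)C)/C=C(/C)C[C@@H](O)[C@@H]12
A5 | alternative 3 | open-chain ynal with terminal alkyne at C4–C5, C6 aldehyde and the acetonide-protected 1,3-diol on C7 (cyclisation substrate) | CC1(C)OCC(CO1)[C@@H](C=O)[C@H](OCc2ccc(OC)cc2)C/C(C)=C\[C@H](O[Si](C(C)C)(C(C)C)C(C)C)CC#C
A6 | alternative 3 | cyclodecadienol with free C6 hydroxyl, O8 4-methoxybenzyl ether, O2 triisopropylsilyl ether and acetonide-protected diol on C7 | CC1(C)OCC(CO1)[C@@H]2[C@H](OCc3ccc(OC)cc3)C/C(C)=C\[C@H](O[Si](C(C)C)(C(C)C)C(C)C)C/C(C)=C/[C@H]2O
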